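## Retrosynthetic overview
1. The target is 5,7,2',5'-tetrahydroxy-6,8,4'-trimethoxyflavone. The last operation is hydrogenolysis of four benzyl ethers.
2. Ring C (the pyranone) is the only ring that is built. It comes from oxidative cyclisation of a 2'-hydroxychalcone, and rings A and B are bought as arenes.
3. The key C–C bond (chalcone Cα–Cβ, which becomes flavone C3–C2) is made by an intermolecular Claisen–Schmidt aldol condensation of an A-ring acetophenone with a B-ring benzaldehyde.
4. A-ring piece: phloroacetophenone → 4,6-di-O-benzyl ether → 3,5-dibromide → Cu-catalysed double methoxylation. The symmetric 3,5-dimethoxy pattern makes the ring-closure regiochemistry unambiguous.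
5. B-ring piece: vanillin → Dakin oxidation → di-O-benzyl ether → Vilsmeier formylation.

Assumption: the SMILES holds no stereocentre, axis or fixed double-bond geometry, so the target is achiral and needs no enantiocontrol. The racemic transient intermediates lose their stereocentres when ring C aromatises.

## Route

Step 1
Reactants: 1 vanillin (4-hydroxy-3-methoxybenzaldehyde)
Product: 3 2-methoxybenzene-1,4-diol (methoxyhydroquinone), via 4-hydroxy-3-methoxyphenyl formate 2 (not isolated)
Conditions: 30% H2O2 (1.2 equiv), NaOH (1.1 equiv), H2O, N2, 0 °C → rt; then HCl to pH 2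
Reagents that add atoms: hydrogen peroxide, OO
Why: Dakin oxidation, in which hydroperoxide adds to the aldehyde of the para-hydroxybenzaldehyde, the electron-rich aryl group migrates to oxygen to give formate 2, and 2 is saponified in the same pot.

Step 2
Reactants: 3 2-methoxybenzene-1,4-diol
Product: 4 1,4-bis(benzyloxy)-2-methoxybenzene
Conditions: BnBr (2.3 equiv), K2CO3 (3 equiv), DMF, N2, 60 °C
Reagents that add atoms: benzyl bromide, BrCc1ccccc1
Why: Double Williamson ether synthesis (SN2 of both phenoxides on benzyl bromide), which also removes the air sensitivity of the hydroquinone.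

Step 3
Reactants: 4 1,4-bis(benzyloxy)-2-methoxybenzene
Product: 6 2,5-bis(benzyloxy)-4-methoxybenzaldehyde, via aryl dimethyliminium salt 5 (not isolated)
Conditions: POCl3 (1.5 equiv), DMF, 0 → 70 °C; then ice-water, rt
Reagents that add atoms: N,N-dimethylformamide, CN(C)C=O; water, O
Why: Vilsmeier–Haack formylation, in which the chloroiminium ion attacks the one unhindered position that is para to OMe and ortho to OBn (the selectivity that turns 1,2,4-trimethoxybenzene into asaraldehyde), and water hydrolyses iminium salt 5.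

Step 4
Reactants: 7 2',4',6'-trihydroxyacetophenone (phloroacetophenone)
Product: 8 4',6'-bis(benzyloxy)-2'-hydroxyacetophenone
Conditions: BnBr (2.1 equiv), K2CO3 (2.5 equiv), DMF, rt → 50 °C
Reagents that add atoms: benzyl bromide, BrCc1ccccc1
Why: Selective Williamson etherification, in which the 4-OH and one of the two equivalent ortho OH groups are alkylated while the remaining ortho OH stays free because it is hydrogen-bonded to the ketone.

Step 5
Reactants: 8 4',6'-bis(benzyloxy)-2'-hydroxyacetophenone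
Product: 9 4',6'-bis(benzyloxy)-3',5'-dibromo-2'-hydroxyacetophenone
Conditions: NBS (2.05 equiv), MeCN, dark, 0 °C → rt
Reagents that add atoms: N-bromosuccinimide, O=C1CCC(=O)N1Br
Why: Electrophilic aromatic bromination at the only two free ring positions, each activated by three oxygen donors, which is far faster than ketone α-bromination or attack on the benzyl groups.

Step 6
Reactants: 9 4',6'-bis(benzyloxy)-3',5'-dibromo-2'-hydroxyacetophenone
Product: 10 4',6'-bis(benzyloxy)-2'-hydroxy-3',5'-dimethoxyacetophenone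
Conditions: NaOMe (25% in MeOH, 8 equiv), CuBr (0.3 equiv), DMF, Ar, 110 °C; acidic work-up
Reagents that add atoms: sodium methoxide, C[O-].[Na+]
Why: Ullmann-type Cu(I)-catalysed methoxylation of aryl bromides (the reaction that makes syringaldehyde from bromovanillin and 6,8-dimethoxyflavones from 6,8-dibromoflavones), with the benzyl ethers and the hindered ketone inert to methoxide.

Step 7
Reactants: 10 4',6'-bis(benzyloxy)-2'-hydroxy-3',5'-dimethoxyacetophenone; 6 2,5-bis(benzyloxy)-4-methoxybenzaldehyde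
Product: 12 (E)-1-[4,6-bis(benzyloxy)-2-hydroxy-3,5-dimethoxyphenyl]-3-[2,5-bis(benzyloxy)-4-methoxyphenyl]prop-2-en-1-one, via racemic β-hydroxyketone aldol adduct 11 (not isolated)
Conditions: KOH (10 equiv, 50% aq), EtOH/THF 2:1, rt, 48 h; acidic work-up
Reagents that add atoms: none
Why: Claisen–Schmidt aldol condensation, in which the methyl ketone enolate adds to the non-enolisable aldehyde and E1cB loss of water from 11 gives the conjugated E-chalcone under thermodynamic control.

Step 8
Reactants: 12 (E)-chalcone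
Product: 15 5,7-bis(benzyloxy)-2-[2,5-bis(benzyloxy)-4-methoxyphenyl]-6,8-dimethoxy-4H-chromen-4-one, via racemic flavanone 13 (not isolated), via racemic 3-iodoflavanone 14 (not isolated)
Conditions: I2 (0.1 equiv), DMSO, 120 °C, 2–4 h; aq Na2S2O3 wash
Reagents that add atoms: none
Why: I2/DMSO oxidative cyclisation, in which intramolecular oxa-Michael addition of the free 2'-OH gives 13, α-iodination gives 14, loss of HI gives the flavone, and DMSO re-oxidises HI to I2, so both transient stereocentres vanish.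

Step 9
Reactants: 15 tetra-O-benzyl flavone
Product: 16 5,7-dihydroxy-2-(2,5-dihydroxy-4-methoxyphenyl)-6,8-dimethoxy-4H-chromen-4-one (target)
Conditions: H2 (1 atm), 10% Pd/C, THF/MeOH 1:1, rt; filtration and concentration under Ar
Reagents that add atoms: none
Why: Catalytic hydrogenolysis cleaves all four benzylic C–O bonds at 1 atm while the methyl ethers and the conjugated flavone C2=C3 bond survive, and the inert work-up protects the hydroquinone B ring from air oxidation.

## Compound list
1 | vanillin (4-hydroxy-3-methoxybenzaldehyde) | COc1cc(C=O)ccc1O | starting material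
2 | 4-hydroxy-3-methoxyphenyl formate | COc1cc(OC=O)ccc1O | intermediate
3 | 2-methoxybenzene-1,4-diol | COc1cc(O)ccc1O | intermediate
4 | 1,4-bis(benzyloxy)-2-methoxybenzene | COc1cc(OCc2ccccc2)ccc1OCc1ccccc1 | intermediate
5 | [2,5-bis(benzyloxy)-4-methoxybenzylidene]dimethyliminium dichlorophosphate | COc1cc(OCc2ccccc2)c(C=[N+](C)C)cc1OCc1ccccc1.[O-]P(Cl)(Cl)=O | intermediate
6 | 2,5-bis(benzyloxy)-4-methoxybenzaldehyde | COc1cc(OCc2ccccc2)c(C=O)cc1OCc1ccccc1 | intermediate
7 | 2',4',6'-trihydroxyacetophenone | CC(=O)c1c(O)cc(O)cc1O | starting material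
8 | 4',6'-bis(benzyloxy)-2'-hydroxyacetophenone | CC(=O)c1c(O)cc(OCc2ccccc2)cc1OCc1ccccc1 | intermediate
9 | 4',6'-bis(benzyloxy)-3',5'-dibromo-2'-hydroxyacetophenone | CC(=O)c1c(O)c(Br)c(OCc2ccccc2)c(Br)c1OCc1ccccc1 | intermediate
10 | 4',6'-bis(benzyloxy)-2'-hydroxy-3',5'-dimethoxyacetophenone | CC(=O)c1c(O)c(OC)c(OCc2ccccc2)c(OC)c1OCc1ccccc1 | intermediate
11 | racemic 1-[4,6-bis(benzyloxy)-2-hydroxy-3,5-dimethoxyphenyl]-3-[2,5-bis(benzyloxy)-4-methoxyphenyl]-3-hydroxypropan-1-one | O=C(CC(O)c1cc(OCc2ccccc2)c(OC)cc1OCc1ccccc1)c1c(O)c(OC)c(OCc2ccccc2)c(OC)c1OCc1ccccc1 | intermediate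
12 | (E)-1-[4,6-bis(benzyloxy)-2-hydroxy-3,5-dimethoxyphenyl]-3-[2,5-bis(benzyloxy)-4-methoxyphenyl]prop-2-en-1-one | O=C(/C=C/c1cc(OCc2ccccc2)c(OC)cc1OCc1ccccc1)c1c(O)c(OC)c(OCc2ccccc2)c(OC)c1OCc1ccccc1 | intermediate
13 | racemic 5,7-bis(benzyloxy)-2-[2,5-bis(benzyloxy)-4-methoxyphenyl]-6,8-dimethoxychroman-4-one | O=C1CC(c2cc(OCc3ccccc3)c(OC)cc2OCc2ccccc2)Oc2c(OC)c(OCc3ccccc3)c(OC)c(OCc3ccccc3)c21 | intermediate
14 | racemic 5,7-bis(benzyloxy)-2-[2,5-bis(benzyloxy)-4-methoxyphenyl]-3-iodo-6,8-dimethoxychroman-4-one (relative configuration of no consequence) | O=C1C(I)C(c2cc(OCc3ccccc3)c(OC)cc2OCc2ccccc2)Oc2c(OC)c(OCc3ccccc3)c(OC)c(OCc3ccccc3)c21 | intermediate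
15 | 5,7-bis(benzyloxy)-2-[2,5-bis(benzyloxy)-4-methoxyphenyl]-6,8-dimethoxy-4H-chromen-4-one | O=c1cc(-c2cc(OCc3ccccc3)c(OC)cc2OCc2ccccc2)oc2c(OC)c(OCc3ccccc3)c(OC)c(OCc3ccccc3)c12 | intermediate
16 | 5,7-dihydroxy-2-(2,5-dihydroxy-4-methoxyphenyl)-6,8-dimethoxy-4H-chromen-4-one (achiral) | COc1cc(O)c(-c2cc(=O)c3c(O)c(OC)c(O)c(OC)c3o2)cc1O | target

## Summary
Total step count: 9. Longest linear sequence: 6 steps (1 → 3 → 4 → 6 → 12 → 15 → 16, and the same length through 7 → 8 → 9 → 10).

## Three steps most likely to fail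

**Step 6 (double methoxylation).** Both bromides are flanked by two ortho substituents, so hydrodebromination or incomplete exchange on the phenoxide/enolisable ketone is the main danger.
- The fallback sets out from 9 (together with 6) and comes back at 15. It moves the C–O coupling to the flavone stage.
- Dibromide 9 is condensed with aldehyde 6 (KOH, EtOH/THF) to (E)-1-[4,6-bis(benzyloxy)-3,5-dibromo-2-hydroxyphenyl]-3-[2,5-bis(benzyloxy)-4-methoxyphenyl]prop-2-en-1-one F1.
- F1 is cyclised with I2/DMSO to 5,7-bis(benzyloxy)-2-[2,5-bis(benzyloxy)-4-methoxyphenyl]-6,8-dibromo-4H-chromen-4-one F2.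
- F2 has neither a free phenoxide nor a methyl ketone. Treating it with NaOMe/CuBr in DMF/MeOH gives 15.
- Any 7-O-debenzylated material from this last reaction still converges on 16 in step 9.

**Step 7 (aldol condensation).** The ketone sits on a hexasubstituted ring and the aldehyde is electron-rich, so conversion may be slow or incomplete.
- The fallback sets out from 6 and 10 and comes back at 15, bypassing 12. It replaces the aldol by an intermolecular Claisen-type acylation.
- Aldehyde 6 is oxidised (NaClO2, NaH2PO4, 2-methyl-2-butene, t-BuOH/H2O) to 2,5-bis(benzyloxy)-4-methoxybenzoic acid F3.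
- F3 is converted with (COCl)2 and cat. DMF in CH2Cl2 into 2,5-bis(benzyloxy)-4-methoxybenzoyl chloride F4.
- F4 is added to the lithium dianion of 10 (LiHMDS 4 equiv, THF, −78 °C → rt) to give 1-[4,6-bis(benzyloxy)-2-hydroxy-3,5-dimethoxyphenyl]-3-[2,5-bis(benzyloxy)-4-methoxyphenyl]propane-1,3-dione F5.
- F5 is cyclodehydrated with cat. p-TsOH in toluene at 90 °C to 15.

**Step 8 (I2/DMSO).** HI at 120 °C can strip the 5-O-benzyl group, and the I2/DMSO couple can iodinate the very electron-rich B ring.
- The fallback sets out from 12 and comes back at 15. It separates ring closure from oxidation and uses no iodine.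
- Chalcone 12 is isomerised with NaOAc in refluxing EtOH and the flavanone 13 is isolated.
- Flavanone 13 is dehydrogenated with DDQ (1.5 equiv) in refluxing dioxane. Hydride abstraction at the doubly activated benzylic C2–H followed by proton loss gives 15.

## Further compounds
F1 | step 6 | (E)-1-[4,6-bis(benzyloxy)-3,5-dibromo-2-hydroxyphenyl]-3-[2,5-bis(benzyloxy)-4-methoxyphenyl]prop-2-en-1-one | O=C(/C=C/c1cc(OCc2ccccc2)c(OC)cc1OCc1ccccc1)c1c(O)c(Br)c(OCc2ccccc2)c(Br)c1OCc1ccccc1
F2 | step 6 | 5,7-bis(benzyloxy)-2-[2,5-bis(benzyloxy)-4-methoxyphenyl]-6,8-dibromo-4H-chromen-4-one | O=c1cc(-c2cc(OCc3ccccc3)c(OC)cc2OCc2ccccc2)oc2c(Br)c(OCc3ccccc3)c(Br)c(OCc3ccccc3)c12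
F3 | step 7 | 2,5-bis(benzyloxy)-4-methoxybenzoic acid | COc1cc(OCc2ccccc2)c(C(=O)O)cc1OCc1ccccc1
F4 | step 7 | 2,5-bis(benzyloxy)-4-methoxybenzoyl chloride | COc1cc(OCc2ccccc2)c(C(=O)Cl)cc1OCc1ccccc1
F5 | step 7 | 1-[4,6-bis(benzyloxy)-2-hydroxy-3,5-dimethoxyphenyl]-3-[2,5-bis(benzyloxy)-4-methoxyphenyl]propane-1,3-dione | O=C(CC(=O)c1cc(OCc2ccccc2)c(OC)cc1OCc1ccccc1)c1c(O)c(OC)c(OCc2ccccc2)c(OC)c1OCc1ccccc1
F0 | step 8 | none | none
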